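**Retrosynthetic overview**

1. Target 29 ⇐ desilylation ⇐ Z-selective enyne cross-metathesis on an 8-allyl group plus acetylation; the trans-4,5-diacetate ⇐ ring Z-olefin C4=C5 (hydroxyl-directed epoxidation, then acetate opening).
2. 8-Allyl/7-OH ⇐ eight-membered α-hydroxy lactone 13, whose carbonyl is C8 (reductive acetylation, allyl delivered from a silicon tether on O7); 7-OH ⇐ 7-chloride by SN2 inversion.
3. Lactone 11 ⇐ trans-2-vinyloxetane 7 + chloroketene: a ketene-Claisen ring expansion that makes O1–C8 and C6–C7 in one operation and breaks O1–C4.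
4. Enabling feature: ring atoms O1, C2, C3, C4 are read as an oxetane whose C4 carries a vinyl group (C5=C6). The 4,5-diol is then a latent Z-olefin inside the allyl ether array O1–C4–C5=C6, C7(OH)–C8 is a masked chloroketene, and the strain of the four-membered ring drives its four-atom enlargement to the oxocane.
5. Ring order: oxetane (4-exo epoxide opening, step 5), then oxocane (ring expansion, step 7). Oxetane 7 ⇐ (S)-octadienol 2 by iodocarbonate cyclisation, which relays one carbinol stereocentre to C2 and C1'.

Key step: step 7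

Remark on numbering: for compounds 10–24, 28, 29 and the F compounds, ring locants are those of the target oxocane: O1, C2 (bears the side chain, carbinol carbon C1'), C3, C4, C5, C6, C7 (bears OH), C8 (bears the five-carbon chain). C3, C4, C5 and C6 of the octadienol chain (compounds 1–5) become C4, C3, C2 and C1'. PMB = 4-methoxybenzyl, TBS = tert-butyldimethylsilyl, TIPS = tri(propan-2-yl)silyl.

Assumption: racemic (5Z)-octa-1,5-dien-3-ol 1 is taken as purchasable (flavour-grade racemate); no single enantiomer is assumed to be on sale.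

**Route**

Step 1
Reactants: 1 rac-(5Z)-octa-1,5-dien-3-ol
Product: 2 (3S,5Z)-octa-1,5-dien-3-ol
Conditions: Ti(OiPr)4, D-(−)-diisopropyl tartrate, t-BuOOH (0.6 equiv), 4 Å molecular sieves, CH2Cl2, −20 °C
Reagents that add atoms: none
Why: Sharpless kinetic resolution: with the D-tartrate the (R)-allylic alcohol should be epoxidised much faster, so the (S)-alcohol is recovered, and the homoallylic Z-olefin is not a substrate for the titanium tartrate system.

Step 2
Reactants: 2 (3S,5Z)-octa-1,5-dien-3-ol
Product: 3 tert-butyl carbonate of 2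
Conditions: Boc2O, DMAP (cat.), MeCN, rt
Reagents that add atoms: di-tert-butyl dicarbonate, CC(C)(C)OC(=O)OC(=O)OC(C)(C)C
Why: DMAP-catalysed O-acylation (carbonate formation) leaves the stereocentre untouched and installs the internal oxygen nucleophile for step 3.

Step 3
Reactants: 3 tert-butyl carbonate
Product: 4 cyclic iodocarbonate
Conditions: IBr, toluene, −80 °C
Reagents that add atoms: iodine monobromide, IBr
Why: Iodocarbonate cyclisation (halocyclisation): the carbonate oxygen closes a six-membered ring onto octadienol C5 of the more electron-rich Z-olefin, anti to iodine, through a chair with both substituents equatorial, which should set C5–O syn to the carbinol oxygen and, by anti addition, the (R)-iodide at C6, while the tert-butyl group leaves as its bromide.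

Step 4
Reactants: 4 cyclic iodocarbonate
Product: 5 syn cis-epoxy alcohol
Conditions: K2CO3, MeOH, rt
Reagents that add atoms: none
Why: Carbonate methanolysis followed by intramolecular Williamson closure: the C5 alkoxide displaces iodide with inversion, which should give the cis-epoxide syn to the free allylic hydroxyl.

Step 5
Reactants: 5 syn cis-epoxy alcohol
Product: 6 trans-vinyloxetane alcohol
Conditions: KOH, DMSO/H2O (4:1), 100 °C
Reagents that add atoms: none
Why: Base-mediated 4-exo-tet opening of a 3,4-epoxy alcohol (intramolecular Williamson-type etherification), the exo mode being the known preference under these conditions: the allylic alkoxide attacks octadienol C5 with inversion, so the syn epoxy alcohol should give the trans-2,4-disubstituted oxetane with (S) at the new C–O carbon (future C2) and free the (S)-carbinol C1'.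

Step 6
Reactants: 6 trans-vinyloxetane alcohol
Product: 7 PMB ether of 6
Conditions: NaH, PMBCl, Bu4NI (cat.), THF/DMF, 0 °C to rt
Reagents that add atoms: 4-methoxybenzyl chloride, COc1ccc(CCl)cc1
Why: Williamson ether synthesis under basic conditions, which the acid-sensitive vinyl oxetane should tolerate.

Step 7
Reactants: 7 PMB-protected trans-vinyloxetane; 8 chloroacetyl chloride
Product: 11 (7S)-chloro oxocenone, via chloroketene 9 (not isolated), via oxonium enolate zwitterion 10 (not isolated)
Conditions: 8 added slowly to 7 and i-Pr2NEt, CH2Cl2, 40 °C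
Reagents that add atoms: none
Why: Proposed new method: chloroketene 9, released from 8 by the amine, is attacked in its plane by the Lewis-basic oxetane oxygen on the side of the ketene hydrogen to give the Z-configured oxonium enolate 10 (Cl anti to O1), and the [3,3]-sigmatropic shift that follows makes C6–C7 while the strained O1–C4 bond breaks, so that O1–C8 and C6–C7 form in one operation; the closest known reaction is the Bellus–Claisen (ketene-Claisen) ring expansion of 2-vinyltetrahydrofurans and 2-vinyltetrahydropyrans with dichloroketene, and new here are the oxetane as the allyl ether and the monochloroketene. The oxocane is not closed end to end but arises by four-atom ring expansion of the oxetane through a bicyclic six-membered transition state, driven by release of the oxetane strain. Because the four-membered ring holds the O1–C8 and C4–C5 bonds eclipsed, this transition state must be boat-like with C6 and C7 folded over the oxetane, which is what delivers the Z-olefin C4=C5 that an eight-membered ring requires. C7 is controlled by C2 through C4: the acyl group has to sit on the oxetane face that carries the vinyl group, this face is anti to the C2 side chain, and with the enolate hydrogen pointing inward the chlorine ends on the outer face, that is (7S), while the C4 stereocentre is consumed. The step needs O-acylation to outrun ketene oligomerisation and [2+2] addition to the vinyl group; the high donor strength of the oxetane oxygen, the poorly nucleophilic monosubstituted olefin and the slow addition of 8 should secure this.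

Step 8
Reactants: 11 (7S)-chloro oxocenone
Product: 13 (7R)-hydroxy oxocenone, via formate 12 (not isolated)
Conditions: HCO2Cs, 18-crown-6, DMF, 40 °C; then MeOH, NaHCO3, 0 °C
Reagents that add atoms: caesium formate, [Cs+].[O-]C=O
Why: SN2 displacement of the α-chloro lactone, activated by the adjacent carbonyl, by formate with inversion should turn (7S)-Cl into (7R)-O, and formate 12, far more labile than the lactone, is removed by mild methanolysis.

Step 9
Reactants: 13 (7R)-hydroxy oxocenone
Product: 14 allyldimethylsilyl ether of 13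
Conditions: CH2=CHCH2SiMe2Cl, imidazole, CH2Cl2, 0 °C
Reagents that add atoms: allyl(chloro)dimethylsilane, C=CC[Si](C)(C)Cl
Why: Silyl ether formation attaches the allyl donor to O7 without touching the lactone.

Step 10
Reactants: 14 allyldimethylsilyl ether
Product: 16 C8 acetoxy ether, via aluminium hemiacetal 15 (not isolated)
Conditions: i-Bu2AlH, CH2Cl2, −78 °C; then pyridine, DMAP, Ac2O, −78 to −20 °C
Reagents that add atoms: acetic anhydride, CC(=O)OC(C)=O
Why: Reductive acetylation: the hydride reduction should stop at aluminium hemiacetal 15, which is acetylated in situ so that the eight-membered lactol never opens; C8 forms as an epimer mixture that the next step erases.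

Step 11
Reactants: 16 C8 acetoxy ether
Product: 19 8-allyl oxocen-7-ol, via oxocarbenium ion 17 (not isolated), via silyl acetate 18 (not isolated)
Conditions: Me3SiOTf (cat.), CH2Cl2 (high dilution), −78 °C; then K2CO3, MeOH, 0 °C
Reagents that add atoms: none
Why: Silicon-tethered intramolecular Hosomi–Sakurai allylation: ionisation to oxocarbenium ion 17 and allyl transfer within the tether through a seven-membered array should deliver the allyl group to the face of C8 that carries O7, giving (8R), cis to O7 and trans to the C2 substituent as is usual for nucleophilic addition to cyclic oxocarbenium ions, and methanolysis of silyl acetate 18 frees the 7-hydroxyl.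

Step 12
Reactants: 19 8-allyl oxocen-7-ol
Product: 20 syn 4,5-epoxy alcohol
Conditions: VO(acac)2 (cat.), t-BuOOH, CH2Cl2, 0 °C to rt
Reagents that add atoms: tert-butyl hydroperoxide, CC(C)(C)OO
Why: Hydroxyl-directed vanadium-catalysed epoxidation of a homoallylic alcohol: oxygen should be delivered to the ring Z-olefin from the face of the 7-hydroxyl to give the (4R,5S)-epoxide, and the disubstituted homoallylic olefin should react before the monosubstituted, more remote allyl group.

Step 13
Reactants: 20 syn 4,5-epoxy alcohol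
Product: 21 7-O-TBS epoxide
Conditions: TBSOTf, 2,6-lutidine, CH2Cl2, −78 °C
Reagents that add atoms: tert-butyldimethylsilyl triflate, CC(C)(C)[Si](C)(C)OS(=O)(=O)C(F)(F)F
Why: Silylation marks O7 as the one oxygen that stays unacetylated and removes the free hydroxyl that could otherwise steer the epoxide opening to C4 by chelation.

Step 14
Reactants: 21 7-O-TBS epoxide
Product: 22 4-hydroxy 5-acetate
Conditions: CsOAc, AcOH, DMF, 90 °C
Reagents that add atoms: acetic acid (delivered as caesium acetate), CC(=O)O
Why: Carboxylate opening of an epoxide by SN2 (anti) attack: acetate should enter at C5 from the face opposite the epoxide because the rear of C4 is screened by the 1,3-related C2 side chain, which retains C4–O as (4R), inverts C5 to (5R) and gives the trans-4,5 pattern; later acetyl migration between O4 and O5 is harmless since both end as acetates.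

Step 15
Reactants: 22 4-hydroxy 5-acetate
Product: 23 C1',C4-diol 5-acetate
Conditions: DDQ, CH2Cl2/pH 7 buffer, 0 °C
Reagents that add atoms: none
Why: Oxidative cleavage of the PMB ether by DDQ, to which the TBS ether, the acetate and the terminal olefin are inert.

Step 16
Reactants: 23 C1',C4-diol 5-acetate
Product: 24 triacetate 7-O-TBS ether
Conditions: Ac2O, pyridine, DMAP (cat.), CH2Cl2, rt
Reagents that add atoms: acetic anhydride, CC(=O)OC(C)=O
Why: Acetylation of the two free secondary hydroxyls at C1' and C4 fixes the final acetate pattern while O7 stays silylated.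

Step 17
Reactants: 25 vinyl bromide; 26 ethynyltri(propan-2-yl)silane
Product: 27 TIPS-capped but-3-en-1-yne
Conditions: PdCl2(PPh3)2, CuI, Et2NH, THF, rt
Reagents that add atoms: none
Why: Sonogashira coupling of a vinyl halide with a terminal alkyne gives the silyl-capped conjugated enyne partner.

Step 18
Reactants: 24 triacetate 7-O-TBS ether; 27 TIPS-capped but-3-en-1-yne
Product: 28 TIPS-capped Z-enyne
Conditions: second-generation Grubbs catalyst RuCl2(=CHPh)(PCy3)(H2IMes), CH2Cl2, 40 °C
Reagents that add atoms: none
Why: Olefin cross-metathesis of a terminal olefin with a silyl-capped conjugated enyne, a pairing known to favour the Z-enyne under kinetic control, while the hindered alkyne and the now saturated ring stay out of the reaction.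

Step 19
Reactants: 28 TIPS-capped Z-enyne
Product: 29 target
Conditions: Bu4NF, AcOH, THF, 0 °C to rt
Reagents that add atoms: none
Why: Fluoride-mediated cleavage of the O–Si and C(sp)–Si bonds, buffered with acetic acid so that the acetates persist; migration of the 5-acetyl group to O7 is disfavoured by their trans-1,3 relation on the ring.

**Compound list**

1 | rac-(5Z)-octa-1,5-dien-3-ol | C=CC(O)C/C=C\CC | starting material
2 | (3S,5Z)-octa-1,5-dien-3-ol | C=C[C@@H](O)C/C=C\CC | intermediate
3 | tert-butyl (3S,5Z)-octa-1,5-dien-3-yl carbonate | C=C[C@@H](OC(=O)OC(C)(C)C)C/C=C\CC | intermediate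
4 | (4S,6R)-4-ethenyl-6-[(1R)-1-iodopropyl]-1,3-dioxan-2-one | C=C[C@@H]1C[C@H]([C@H](I)CC)OC(=O)O1 | intermediate
5 | (2S)-1-[(2R,3S)-3-ethyloxiran-2-yl]but-3-en-2-ol | C=C[C@@H](O)C[C@H]1O[C@H]1CC | intermediate
6 | (1S)-1-[(2S,4S)-4-ethenyloxetan-2-yl]propan-1-ol | C=C[C@@H]1C[C@@H]([C@@H](O)CC)O1 | intermediate
7 | (2S,4S)-2-ethenyl-4-{(1S)-1-[(4-methoxyphenyl)methoxy]propyl}oxetane | C=C[C@@H]1C[C@@H]([C@@H](OCc2ccc(OC)cc2)CC)O1 | intermediate
8 | chloroacetyl chloride | ClCC(Cl)=O | starting material
9 | chloroketene | ClC=C=O | intermediate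
10 | oxonium enolate zwitterion of 7 (O-acyl group cis to the vinyl group, Cl cis to O−) | C=C[C@@H]1C[C@@H]([C@@H](OCc2ccc(OC)cc2)CC)[O+]1/C([O-])=C/Cl | intermediate
11 | (2S,4Z,7S)-7-chloro-2-{(1S)-1-[(4-methoxyphenyl)methoxy]propyl}-2,3,6,7-tetrahydrooxocin-8-one (lactone, target locants) | O=C1O[C@H]([C@@H](OCc2ccc(OC)cc2)CC)C/C=C\C[C@@H]1Cl | intermediate
12 | (2S,4Z,7R)-2-{(1S)-1-[(4-methoxyphenyl)methoxy]propyl}-8-oxo-2,3,6,7-tetrahydrooxocin-7-yl formate | O=C1O[C@H]([C@@H](OCc2ccc(OC)cc2)CC)C/C=C\C[C@H]1OC=O | intermediate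
13 | (2S,4Z,7R)-7-hydroxy-2-{(1S)-1-[(4-methoxyphenyl)methoxy]propyl}-2,3,6,7-tetrahydrooxocin-8-one | O=C1O[C@H]([C@@H](OCc2ccc(OC)cc2)CC)C/C=C\C[C@H]1O | intermediate
14 | (2S,4Z,7R)-7-{[dimethyl(prop-2-enyl)silyl]oxy}-2-{(1S)-1-[(4-methoxyphenyl)methoxy]propyl}-2,3,6,7-tetrahydrooxocin-8-one | O=C1O[C@H]([C@@H](OCc2ccc(OC)cc2)CC)C/C=C\C[C@H]1O[Si](C)(C)CC=C | intermediate
15 | diisobutylaluminium lactolate of 14 (C8 epimers) | CC(C)C[Al](CC(C)C)OC1O[C@H]([C@@H](OCc2ccc(OC)cc2)CC)C/C=C\C[C@H]1O[Si](C)(C)CC=C | intermediate
16 | (2S,4Z,7R)-7-{[dimethyl(prop-2-enyl)silyl]oxy}-2-{(1S)-1-[(4-methoxyphenyl)methoxy]propyl}-3,6,7,8-tetrahydro-2H-oxocin-8-yl acetate (C8 epimers) | CC(=O)OC1O[C@H]([C@@H](OCc2ccc(OC)cc2)CC)C/C=C\C[C@H]1O[Si](C)(C)CC=C | intermediate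
17 | cyclic oxocarbenium ion (O1=C8) formed from 16 by loss of acetate | [CH]1=[O+][C@H]([C@@H](OCc2ccc(OC)cc2)CC)C/C=C\C[C@H]1O[Si](C)(C)CC=C | intermediate
18 | acetoxy(dimethyl)silyl ether of 19 | C=CC[C@H]1O[C@H]([C@@H](OCc2ccc(OC)cc2)CC)C/C=C\C[C@H]1O[Si](C)(C)OC(C)=O | intermediate
19 | (2S,4Z,7R,8R)-2-{(1S)-1-[(4-methoxyphenyl)methoxy]propyl}-8-(prop-2-enyl)-3,6,7,8-tetrahydro-2H-oxocin-7-ol | C=CC[C@H]1O[C@H]([C@@H](OCc2ccc(OC)cc2)CC)C/C=C\C[C@H]1O | intermediate
20 | (2S,4R,5S,7R,8R)-4,5-epoxy-2-{(1S)-1-[(4-methoxyphenyl)methoxy]propyl}-8-(prop-2-enyl)oxocan-7-ol (epoxide cis to 7-OH) | C=CC[C@H]1O[C@H]([C@@H](OCc2ccc(OC)cc2)CC)C[C@H]3O[C@H]3C[C@H]1O | intermediate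
21 | 7-O-tert-butyldimethylsilyl ether of 20 | C=CC[C@H]1O[C@H]([C@@H](OCc2ccc(OC)cc2)CC)C[C@H]3O[C@H]3C[C@H]1O[Si](C)(C)C(C)(C)C | intermediate
22 | (2S,4R,5R,7R,8R)-7-[(tert-butyldimethylsilyl)oxy]-4-hydroxy-2-{(1S)-1-[(4-methoxyphenyl)methoxy]propyl}-8-(prop-2-enyl)oxocan-5-yl acetate | C=CC[C@H]1O[C@H]([C@@H](OCc2ccc(OC)cc2)CC)C[C@@H](O)[C@H](OC(C)=O)C[C@H]1O[Si](C)(C)C(C)(C)C | intermediate
23 | (2S,4R,5R,7R,8R)-7-[(tert-butyldimethylsilyl)oxy]-4-hydroxy-2-[(1S)-1-hydroxypropyl]-8-(prop-2-enyl)oxocan-5-yl acetate | C=CC[C@H]1O[C@H]([C@@H](O)CC)C[C@@H](O)[C@H](OC(C)=O)C[C@H]1O[Si](C)(C)C(C)(C)C | intermediate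
24 | (1S)-1-[(2S,4R,5R,7R,8R)-4,5-diacetoxy-7-[(tert-butyldimethylsilyl)oxy]-8-(prop-2-enyl)oxocan-2-yl]propyl acetate | C=CC[C@H]1O[C@H]([C@H](CC)OC(C)=O)C[C@@H](OC(C)=O)[C@H](OC(C)=O)C[C@H]1O[Si](C)(C)C(C)(C)C | intermediate
25 | vinyl bromide | C=CBr | starting material
26 | ethynyltri(propan-2-yl)silane | C#C[Si](C(C)C)(C(C)C)C(C)C | starting material
27 | (but-3-en-1-yn-1-yl)tri(propan-2-yl)silane | C=CC#C[Si](C(C)C)(C(C)C)C(C)C | intermediate
28 | (1S)-1-[(2S,4R,5R,7R,8R)-4,5-diacetoxy-7-[(tert-butyldimethylsilyl)oxy]-8-{(2Z)-5-[tri(propan-2-yl)silyl]pent-2-en-4-yn-1-yl}oxocan-2-yl]propyl acetate | CC(C)[Si](C#C/C=C\C[C@H]1O[C@H]([C@H](CC)OC(C)=O)C[C@@H](OC(C)=O)[C@H](OC(C)=O)C[C@H]1O[Si](C)(C)C(C)(C)C)(C(C)C)C(C)C | intermediate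
29 | (1S)-1-[(2S,4R,5R,7R,8R)-4,5-diacetoxy-7-hydroxy-8-[(2Z)-pent-2-en-4-yn-1-yl]oxocan-2-yl]propyl acetate | C#C/C=C\C[C@H]1O[C@H]([C@H](CC)OC(C)=O)C[C@@H](OC(C)=O)[C@H](OC(C)=O)C[C@H]1O | target

**Step count and risks**

Total: 19 steps. Longest linear sequence: 18 steps (steps 1–16, 18, 19); step 17 is a one-step branch.

Steps most likely to fail:

1. Step 7 (key step, proposed method). The chloroketene may oligomerise faster than the ether oxygen captures it, chloride may open the acylated oxetane, or the facial course may erode. Fallback, a stepwise ketene-acetal Claisen ring expansion of the kind known for vinyl-substituted 1,3-dioxanes, setting out from 7: dilute H2SO4 in THF/H2O should hydrolyse the oxetane at its allylic carbon to the 1,3-diol F1 (C2–O untouched; the allylic carbinol forms as a mixture, which does not matter because this centre becomes sp2). Acetal exchange with phenylselanylacetaldehyde diethyl acetal (pyridinium tosylate, toluene, heat) should give the selenoacetal F2, NaIO4 the selenoxide F3, and heating with DBU in xylene the ketene acetal F4, which should rearrange in the same pot to the lactone F5. Davis oxidation of its potassium enolate (KN(SiMe3)2, 2-(phenylsulfonyl)-3-phenyloxaziridine, −78 °C) is expected to hydroxylate the outer face to the (7S)-alcohol F6, and Mitsunobu inversion with formic acid (PPh3, diisopropyl azodicarboxylate) returns to the route at formate 12. This path also avoids the chloride displacement of step 8.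

2. Step 14. Acetate may attack C4 instead of C5, or the ring oxygen may participate across the ring under the forcing conditions, either of which gives the wrong 4,5-diastereomer or rearranged ethers. Fallback, regiocontrol handed from the substrate to a chiral catalyst with water as nucleophile, setting out from 21: hydrolytic opening under the cobalt salen complex (salen)Co(OAc) (trivalent cobalt; salen = N,N′-bis(3,5-di-tert-butylsalicylidene)cyclohexane-1,2-diaminate, ligand enantiomer chosen to match attack at C5) should give the diol F7; DDQ should then remove the PMB group to give the triol F8, and acetylation (Ac2O, pyridine, DMAP) returns to the route at 24.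

3. Step 11. Allyl transfer may occur between molecules from the less hindered face, or the silyl tether may be lost before ionisation, giving the 8-epimer or no C-allylation.

**Further compounds**

F1 | step 7 | (5S,6S)-6-[(4-methoxyphenyl)methoxy]oct-1-ene-3,5-diol (C3 epimers) | C=CC(O)C[C@H](O)[C@@H](OCc1ccc(OC)cc1)CC
F2 | step 7 | (6S)-4-ethenyl-6-{(1S)-1-[(4-methoxyphenyl)methoxy]propyl}-2-[(phenylselanyl)methyl]-1,3-dioxane | C=CC1C[C@@H]([C@@H](OCc2ccc(OC)cc2)CC)OC(C[Se]c2ccccc2)O1
F3 | step 7 | selenoxide of F2 | C=CC1C[C@@H]([C@@H](OCc2ccc(OC)cc2)CC)OC(C[Se](=O)c2ccccc2)O1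
F4 | step 7 | (6S)-4-ethenyl-6-{(1S)-1-[(4-methoxyphenyl)methoxy]propyl}-2-methylidene-1,3-dioxane | C=CC1C[C@@H]([C@@H](OCc2ccc(OC)cc2)CC)OC(=C)O1
F5 | step 7 | (2S,4Z)-2-{(1S)-1-[(4-methoxyphenyl)methoxy]propyl}-2,3,6,7-tetrahydrooxocin-8-one | O=C1O[C@H]([C@@H](OCc2ccc(OC)cc2)CC)C/C=C\CC1
F6 | step 7 | (2S,4Z,7S)-7-hydroxy-2-{(1S)-1-[(4-methoxyphenyl)methoxy]propyl}-2,3,6,7-tetrahydrooxocin-8-one | O=C1O[C@H]([C@@H](OCc2ccc(OC)cc2)CC)C/C=C\C[C@@H]1O
F7 | step 14 | (2S,4R,5R,7R,8R)-7-[(tert-butyldimethylsilyl)oxy]-2-{(1S)-1-[(4-methoxyphenyl)methoxy]propyl}-8-(prop-2-enyl)oxocane-4,5-diol | C=CC[C@H]1O[C@H]([C@@H](OCc2ccc(OC)cc2)CC)C[C@@H](O)[C@H](O)C[C@H]1O[Si](C)(C)C(C)(C)C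
F8 | step 14 | (2S,4R,5R,7R,8R)-7-[(tert-butyldimethylsilyl)oxy]-2-[(1S)-1-hydroxypropyl]-8-(prop-2-enyl)oxocane-4,5-diol | C=CC[C@H]1O[C@H]([C@@H](O)CC)C[C@@H](O)[C@H](O)C[C@H]1O[Si](C)(C)C(C)(C)C
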